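**Assumptions.** The target has no stereocenters. The carbinol carbon bears two identical methyls, so the compound is achiral, and no step needs stereocontrol. Genistein (the soy isoflavone) is treated as a commercial starting material.

## Retrosynthetic overview
1. Target **15** comes from global MOM removal of **14**. **14** comes from allyl→prenyl cross-metathesis of the 6-allyl-5-hydroxy chromone **12**. **12** comes from a thermal Claisen rearrangement of the 5-O-allyl ether **11**. C4a is blocked, so the allyl can only go to C6, which fixes the regiochemistry.
2. The saturated B-ring chain (3-hydroxy-3-methylbutyl) comes from hydrogenation of the enol **9**. **9** comes from cross-metathesis of the 3'-allyl compound **7** with 2-methylbut-3-en-2-ol. **7** comes from a Claisen rearrangement of the 4'-O-allyl ether (positions 3' and 5' are equivalent).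
3. The strategy is to "walk" two allyl groups onto intact genistein with two regiospecific Claisen rearrangements and edit them by cross-metathesis into two different C5 side chains. No C3–aryl coupling and no pyranone or benzene ring is built.
4. The B-ring chain is made first, so the alkene reduction never sees the A-ring prenyl. The three phenols are differentiated in order of acidity: 7-OH, then 4'-OH, then the chelated 5-OH.

## Route

**Step 1**
Reactants: **1** genistein; **2** chloromethyl methyl ether (MOMCl)
Product: **3** 7-O-MOM-genistein
Conditions: MOMCl (1.05 equiv), K2CO3 (1.1 equiv), DMF, 0 °C → rt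
Reagents that add atoms: MOMCl, ClCOC
Why: The 7-OH is by far the most acidic phenol (vinylogous acid), and the 5-OH is chelated to C4=O, so a Williamson-type etherification with one equivalent of electrophile is selective for O-7. No stereocenter is involved.

**Step 2**
Reactants: **3**; **4** allyl bromide
Product: **5** 4'-O-allyl-7-O-MOM-genistein
Conditions: allyl bromide (1.5 equiv), K2CO3, acetone, reflux
Reagents that add atoms: allyl bromide, C=CCBr
Why: Only the 4'-OH is left as a free, unchelated phenol, so it is O-alkylated. The 5-OH stays untouched, and the MOM group is base-stable.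

**Step 3**
Reactants: **5**
Product: **6** 3'-allyl-4'-hydroxy-7-O-MOM-genistein
Conditions: PhNEt2, 200 °C (microwave or sealed tube), 1 h
Reagents that add atoms: none (isomerization)
Why: Aromatic Claisen [3,3] rearrangement. The para position is occupied by the chromone, and C3' and C5' are equivalent, so there is a single regioisomer. No stereocenter forms. The amine solvent buffers the MOM group.

**Step 4**
Reactants: **6**; **2** MOMCl
Product: **7** 3'-allyl-4',7-bis-O-MOM-genistein
Conditions: MOMCl, iPr2NEt, CH2Cl2, 0 °C → rt
Reagents that add atoms: MOMCl, ClCOC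
Why: The new phenol is protected so that only the chelated 5-OH is free later for allylation (Step 7). The chelated 5-OH is inert to these mild conditions.

**Step 5**
Reactants: **7**; **8** 2-methylbut-3-en-2-ol
Product: **9** E-enol ArCH2CH=CH–C(CH3)2OH (bis-MOM, 5-OH)
Conditions: Hoveyda–Grubbs II (5 mol%), 1,4-benzoquinone (10 mol%), CH2Cl2, 40 °C, 16 h (alkene **8** in 10-fold excess)
Reagents that add atoms: 2-methylbut-3-en-2-ol, C=CC(C)(C)O
Why: Olefin cross-metathesis between a terminal allylarene and a vinyl carbinol. The tertiary alcohol is tolerated, the excess partner suppresses homodimerization, and benzoquinone suppresses Ru–H isomerization. The new alkene geometry is irrelevant because it is removed in Step 6.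

**Step 6**
Reactants: **9**
Product: **10** 3'-(3-hydroxy-3-methylbutyl)-4',7-bis-O-MOM-genistein
Conditions: H2 (1 atm), RhCl(PPh3)3 (5 mol%), toluene/EtOH, rt
Reagents that add atoms: none (H2 adds only H)
Why: Wilkinson hydrogenation reduces the 1,2-disubstituted alkene but leaves the conjugated chromone C2=C3 bond and the aryl MOM ethers alone. No stereocenter is created, because the carbinol is achiral.

**Step 7**
Reactants: **10**; **4** allyl bromide
Product: **11** 5-O-allyl-4',7-bis-O-MOM-3'-(3-hydroxy-3-methylbutyl)genistein
Conditions: allyl bromide (3 equiv), Cs2CO3, DMF, 60 °C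
Reagents that add atoms: allyl bromide, C=CCBr
Why: The chelated 5-OH is the only phenol left, and Cs2CO3 with mild heat alkylates it. The tertiary alcohol is not acidic enough to be alkylated.

**Step 8**
Reactants: **11**
Product: **12** 6-allyl-5-hydroxy-4',7-bis-O-MOM-3'-(3-hydroxy-3-methylbutyl)isoflavone
Conditions: PhNEt2, 200 °C (microwave), 45 min
Reagents that add atoms: none (isomerization)
Why: Claisen [3,3] rearrangement of the aryl allyl ether. C4a is substituted, so the only available ortho carbon is C6, and the 5-OH re-forms its chelate. There is no C6/C8 ambiguity, and no stereocenter is involved.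

**Step 9**
Reactants: **12**; **13** 2-methyl-2-butene
Product: **14** 6-prenyl-5-hydroxy-4',7-bis-O-MOM-3'-(3-hydroxy-3-methylbutyl)isoflavone
Conditions: Hoveyda–Grubbs II (10 mol%), 2-methyl-2-butene (about 30 equiv), CH2Cl2, 40 °C, sealed tube, 24 h
Reagents that add atoms: 2-methyl-2-butene, CC=C(C)C
Why: Cross-metathesis converts ArCH2CH=CH2 into ArCH2CH=CMe2 (propene is lost). The excess trisubstituted alkene drives the reaction. The free chelated phenol and the tertiary alcohol are tolerated, and no stereocenter is involved.

**Step 10**
Reactants: **14**
Product: **15** Coloratanin A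
Conditions: 3 M aq. HCl, MeOH/THF (1:1), 40 °C, 4 h
Reagents that add atoms: none (MOM groups are lost as CH2O and MeOH)
Why: Acetal hydrolysis removes both aryl MOM ethers and regenerates the 7-OH and 4'-OH. The prenyl group, the tertiary alcohol, the chromone and the stereochemical status of the product are unchanged, because the target is achiral.

## Compound list
1 | genistein | O=c1c(-c2ccc(O)cc2)coc2cc(O)cc(O)c12 | starting material
2 | chloromethyl methyl ether (MOMCl) | ClCOC | starting material (reagent)
3 | 7-O-MOM-genistein | COCOc1cc(O)c2c(=O)c(-c3ccc(O)cc3)coc2c1 | intermediate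
4 | allyl bromide | C=CCBr | starting material (reagent)
5 | 4'-O-allyl-7-O-MOM-genistein | COCOc1cc(O)c2c(=O)c(-c3ccc(OCC=C)cc3)coc2c1 | intermediate
6 | 3'-allyl-4'-hydroxy-7-O-MOM-genistein | COCOc1cc(O)c2c(=O)c(-c3ccc(O)c(CC=C)c3)coc2c1 | intermediate
7 | 3'-allyl-4',7-bis-O-MOM-genistein | COCOc1cc(O)c2c(=O)c(-c3ccc(OCOC)c(CC=C)c3)coc2c1 | intermediate
8 | 2-methylbut-3-en-2-ol | C=CC(C)(C)O | starting material (reagent)
9 | E-enol cross-metathesis product | COCOc1cc(O)c2c(=O)c(-c3ccc(OCOC)c(C/C=C/C(C)(C)O)c3)coc2c1 | intermediate
10 | 3'-(3-hydroxy-3-methylbutyl)-4',7-bis-O-MOM-genistein | COCOc1cc(O)c2c(=O)c(-c3ccc(OCOC)c(CCC(C)(C)O)c3)coc2c1 | intermediate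
11 | 5-O-allyl derivative of 10 | COCOc1cc(OCC=C)c2c(=O)c(-c3ccc(OCOC)c(CCC(C)(C)O)c3)coc2c1 | intermediate
12 | 6-allyl-5-hydroxy isoflavone (bis-MOM) | C=CCc1c(OCOC)cc2occ(-c3ccc(OCOC)c(CCC(C)(C)O)c3)c(=O)c2c1O | intermediate
13 | 2-methyl-2-butene | CC=C(C)C | starting material (reagent)
14 | 6-prenyl bis-MOM isoflavone | CC(C)=CCc1c(OCOC)cc2occ(-c3ccc(OCOC)c(CCC(C)(C)O)c3)c(=O)c2c1O | intermediate
15 | Coloratanin A (achiral) | CC(C)=CCc1c(O)cc2occ(-c3ccc(O)c(CCC(C)(C)O)c3)c(=O)c2c1O | target

## Totals
Total steps: 10. Longest linear sequence: 10 (1 → 3 → 5 → 6 → 7 → 9 → 10 → 11 → 12 → 14 → 15, counting steps).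

**Three steps most likely to fail:**
1. **Step 9** (allyl → prenyl cross-metathesis on a hindered, ortho-disubstituted phenolic allylarene; risks are isomerization to the propenyl compound and incomplete conversion). Fallback: oxidatively cleave the allyl group of **12** (cat. OsO4, NaIO4) to the arylacetaldehyde, then do a Wittig olefination with Ph3P=CMe2 (excess, from isopropyltriphenylphosphonium iodide) to give **14**.
2. **Step 8** (and Step 3) (200 °C Claisen on a substrate carrying MOM ethers and a tertiary alcohol; risks are MOM loss and dehydration). Fallback: drop the Claisen approach. Instead make the 6-prenyl A ring de novo by ortho-lithiation/prenylation of 1,3,5-tris(MOM)phloroglucinol, and assemble the isoflavone by Pd-catalysed α-arylation of the corresponding acetophenone with 4-bromo-2-(3-hydroxy-3-methylbutyl)phenol (made from dihydrocoumarin and MeMgBr), followed by DMF-DMA cyclization.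
3. **Step 10** (acid-mediated MOM removal; risks are cyclization of the prenyl group onto the 5-OH to give a chromane, and dehydration of the tertiary alcohol). Fallback: change the protecting-group strategy to SEM ethers at O-7 and O-4' from Steps 1 and 4, which survive the Claisen and metathesis steps, and remove them under non-acidic conditions (TBAF/ethylenediamine, THF, 50 °C).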